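3 questions stand for this flask, and one count answers the first and ties the other two together.

- north-east: starting complex 1.4 M; incoming ligand 0.56 M; run made earlier
- flask: starting complex 1.4 M; incoming ligand 1.12 M; time 15 d

- north-east (time / h: complex with one exchanged / %, complex with two exchanged / %): 5.00: 11.9, 2.2; 12.0: 19.5, 4.1; 25.0: 24.3, 4.9; 40.0: 25.1, 7.7

(scatter of a reading: 1 percentage point)

- what may be going on: complex with one exchanged + incoming ligand -> leaving ligand + complex with two exchanged; starting complex + incoming ligand -> leaving ligand + complex with one exchanged; starting complex -> decomposition product
- the reaction counts as stopped when no species that holds the starting complex changes by six tenths of a point or more over the second half of the time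
- no earlier run changes the charge of incoming ligand; that part of a forecast is a guess

- which holds at 15 d: what has brought the reaction to rest, or that it has not come to rest (it is still moving / all of the starting complex has reacted / the incoming ligand has run out first / forward and back rates have come level)
- amount of complex with one exchanged at 15 d, in percent of the starting complex charged
- amount of complex with two exchanged at 15 d, in percent of the starting complex charged

- Each complex with one exchanged holds one incoming ligand and each complex with two exchanged holds 2, so the exchange count, [complex with one exchanged] + 2 [complex with two exchanged] in percent of the starting complex charged, climbs towards the exchange budget, the incoming ligand charged per starting complex charged: 80.0% in this flask.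
- The north-east run had a budget of 40.0%, and its count reads 40.5% at 40.0 h: within the scatter of the readings, that count has reached the budget.
- Slope: taking the decay of the incoming ligand as first order, the north-east count of 16.3% at 5.00 h gives a decay constant, as read, of 0.105 h⁻¹, a half-life of 6.62 h. Carrying this over to the flask is a guess, and it gives the count a starting slope of 0.0837 h⁻¹, as a fraction of the starting complex charged.
- Knee: by this reckoning, 5 half-lives leave 3.12% of the incoming ligand in the flask, and that span of 33.1 h is far shorter than 15 d.
- Level: the count should lie flat at 80.0% by 15 d, with the incoming ligand as limiting reagent.
- The forecast says the incoming ligand has run out first, with 35% (28% to 40%) of complex with one exchanged and 22.5% (19% to 27%) of complex with two exchanged; its ground: “The ligand balance is the key”.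
- The flask ends as follows: the incoming ligand has run out first, with 32.7% of complex with one exchanged and 23.7% of complex with two exchanged, and the forecast holds on each. Incoming ligand stands at 4.82% of its charge at 1.50 d and 0% at 15.0 d.

    complex with one exchanged + incoming ligand → leaving ligand + complex with two exchanged (k = 0.00135 M⁻¹ min⁻¹)
    starting complex + incoming ligand → leaving ligand + complex with one exchanged (k = 0.00108 M⁻¹ min⁻¹)
    starting complex → decomposition product (k = 1.10 × 10⁻⁶ min⁻¹)

- The flask's count at 15 d is 80.1% against the budget of 80.0%. The neighbour charged with 0.45 M of incoming ligand has a budget of 32.1%, and at 15 d its incoming ligand stands at 0%. It holds 22.2% of complex with one exchanged and 4.98% of complex with two exchanged, a count of 32.2%. Its starting complex stands at 71.1%.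

(Readings and results are calculated for substances that don't exist, noise included.)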